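The cis-fused α-methylene-γ-butyrolactone (O1–C2–C3–C3a–C7a, benzofuranone numbering) is read as the [2+2+1] adduct of an aldehyde C=O, the internal π-bond of a terminal allene and carbon monoxide. An allenic hetero-Pauson–Khand reaction of acyclic allenyl aldehyde 19, catalysed by Ru3(CO)12, therefore closes the cyclohexane (C3a–C7a), brings in the lactone carbonyl (C2–C3) and forms O1–C2 in a single operation, fixing the cis ring fusion. The precursor is a linear chain that already holds the C4–C7 stereochemistry, assembled by a substrate-controlled Ireland–Claisen rearrangement (C5, quaternary C6), Felkin–Anh ethynylation (C4) and Crabbé homologation; the epoxy aldehyde is installed last.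

Key step: step 14

Remark: locants in the text follow 1-benzofuran-2-one numbering of the target (O1; C2 lactone carbonyl; C3 methylidene-bearing carbon; C3a and C7a ring fusion; C4 ester carbon; C5 oxiranyl-bearing carbon; C6 quaternary carbon; C7 carbinol carbon) and are also used for the corresponding carbons of the acyclic intermediates.

Remark: compounds 1 and 7 are taken as commercial.

Step 1
Reactants: 1 methyl (4S)-2,2-dimethyl-1,3-dioxolane-4-carboxylate
Product: 3 (4R)-4-ethynyl-2,2-dimethyl-1,3-dioxolane, via aldehyde 2 (not isolated)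
Conditions: DIBAL-H (1.05 equiv), CH2Cl2, −78 °C; then MeOH, dimethyl (1-diazo-2-oxopropyl)phosphonate, K2CO3, −78 °C → rt
Reagents that add atoms: dimethyl (1-diazo-2-oxopropyl)phosphonate, CC(=O)C(=[N+]=[N-])P(=O)(OC)OC
Why: Partial ester reduction stops at the aluminium hemiacetal, and the released α-alkoxy aldehyde is homologated in the same pot by the Ohira–Bestmann variant of the Seyferth–Gilbert reaction, conditions mild enough to leave the dioxolane stereocentre (future C7) untouched.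

Step 2
Reactants: 3 (4R)-4-ethynyl-2,2-dimethyl-1,3-dioxolane
Product: 4 methyl 3-[(4R)-2,2-dimethyl-1,3-dioxolan-4-yl]prop-2-ynoate
Conditions: n-BuLi, THF, −78 °C; ClCO2Me, −78 → 0 °C
Reagents that add atoms: methyl chloroformate, COC(=O)Cl
Why: C-acylation of the lithium acetylide with a chloroformate is a standard route to ynoates and does not touch the stereocentre.

Step 3
Reactants: 4 methyl 3-[(4R)-2,2-dimethyl-1,3-dioxolan-4-yl]prop-2-ynoate
Product: 5 methyl (2Z)-3-[(4R)-2,2-dimethyl-1,3-dioxolan-4-yl]but-2-enoate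
Conditions: Me2CuLi (from MeLi and CuI), THF, −78 °C; NH4Cl (aq), −78 °C
Reagents that add atoms: lithium dimethylcuprate, [Li+].C[Cu-]C
Why: Syn-carbocupration of the ynoate followed by cold protonation places the new methyl cis to hydrogen, so the dioxolanyl group ends up cis to the ester and the Z-trisubstituted alkene is set stereospecifically.

Step 4
Reactants: 5 methyl (2Z)-3-[(4R)-2,2-dimethyl-1,3-dioxolan-4-yl]but-2-enoate
Product: 6 (2Z)-3-[(4R)-2,2-dimethyl-1,3-dioxolan-4-yl]but-2-en-1-ol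
Conditions: DIBAL-H (2.5 equiv), CH2Cl2, −78 °C; potassium sodium tartrate (aq)
Reagents that add atoms: none
Why: 1,2-Reduction of the enoate by the aluminium hydride gives the allylic alcohol without touching the alkene geometry, and the non-acidic work-up keeps the acetonide and prevents lactonisation.

Step 5
Reactants: 6 (2Z)-3-[(4R)-2,2-dimethyl-1,3-dioxolan-4-yl]but-2-en-1-ol; 7 3-methylbut-2-enoyl chloride
Product: 8 (2Z)-3-[(4R)-2,2-dimethyl-1,3-dioxolan-4-yl]but-2-en-1-yl 3-methylbut-2-enoate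
Conditions: pyridine, DMAP (cat.), CH2Cl2, 0 °C
Reagents that add atoms: none
Why: Nucleophile-catalysed O-acylation of the primary allylic alcohol should be clean, and pyridine in place of a trialkylamine avoids vinylketene formation and deconjugation of the acyl group.

Step 6
Reactants: 8 (2Z)-3-[(4R)-2,2-dimethyl-1,3-dioxolan-4-yl]but-2-en-1-yl 3-methylbut-2-enoate
Product: 11 (2S,3S)-3-[(4R)-2,2-dimethyl-1,3-dioxolan-4-yl]-3-methyl-2-(prop-1-en-2-yl)pent-4-en-1-ol, via silyl ketene acetal 9 (not isolated), via trimethylsilyl ester 10 (not isolated)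
Conditions: LDA, THF, −78 °C; Me3SiCl, −78 → 50 °C; then LiAlH4, THF, 0 °C
Reagents that add atoms: none
Why: In this Ireland–Claisen rearrangement, γ-deprotonation of the s-cis senecioate should give the (1Z)-silyl dienol ether 9, whose chair [3,3] shift onto the Z-alkene, anti to the allylic C–O bond with the dioxolane C–H eclipsing the alkene (A(1,3) control), sets quaternary C6 and C5 together and creates the C6 vinyl group, before ester 10 is reduced in the same flask.

Step 7
Reactants: 11 (2S,3S)-3-[(4R)-2,2-dimethyl-1,3-dioxolan-4-yl]-3-methyl-2-(prop-1-en-2-yl)pent-4-en-1-ol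
Product: 12 (2S,3S)-3-[(4R)-2,2-dimethyl-1,3-dioxolan-4-yl]-3-methyl-2-(prop-1-en-2-yl)pent-4-enal
Conditions: Dess–Martin periodinane, NaHCO3, CH2Cl2, 0 °C; used crude
Reagents that add atoms: none
Why: Buffered Dess–Martin oxidation is neutral enough to deliver the β,γ-unsaturated aldehyde without epimerisation at C5 or migration of the isopropenyl double bond into conjugation.

Step 8
Reactants: 12 (2S,3S)-3-[(4R)-2,2-dimethyl-1,3-dioxolan-4-yl]-3-methyl-2-(prop-1-en-2-yl)pent-4-enal
Product: 13 (3R,4S,5S)-5-[(4R)-2,2-dimethyl-1,3-dioxolan-4-yl]-5-methyl-4-(prop-1-en-2-yl)hept-6-en-1-yn-3-ol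
Conditions: HC≡CMgBr, THF, −78 → −20 °C; NH4Cl (aq)
Reagents that add atoms: ethynylmagnesium bromide, C#C[Mg]Br
Why: Grignard 1,2-addition under Felkin–Anh control, with the quaternary carbon anti to the weakly basic acetylide and the isopropenyl group flanking the carbonyl oxygen, should give the (3R)-carbinol that becomes C4.

Step 9
Reactants: 13 (3R,4S,5S)-5-[(4R)-2,2-dimethyl-1,3-dioxolan-4-yl]-5-methyl-4-(prop-1-en-2-yl)hept-6-en-1-yn-3-ol
Product: 15 (4S,5S,6S)-6-[(4R)-2,2-dimethyl-1,3-dioxolan-4-yl]-6-methyl-5-(prop-1-en-2-yl)octa-1,2,7-trien-4-ol, via Mannich base 14 (not isolated)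
Conditions: (CH2O)n, CuI (copper iodide, 0.5 equiv), Cy2NH, 1,4-dioxane, reflux
Reagents that add atoms: formaldehyde (as paraformaldehyde), C=O
Why: The Crabbé homologation converts the terminal alkyne through propargylic amine 14 and a copper-mediated 1,5-hydride shift into the terminal allene, tolerates the free propargylic hydroxyl and does not touch the carbinol stereocentre (its descriptor changes only by priority).

Step 10
Reactants: 15 (4S,5S,6S)-6-[(4R)-2,2-dimethyl-1,3-dioxolan-4-yl]-6-methyl-5-(prop-1-en-2-yl)octa-1,2,7-trien-4-ol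
Product: 16 (4S,5S,6S)-6-[(4R)-2,2-dimethyl-1,3-dioxolan-4-yl]-6-methyl-5-(prop-1-en-2-yl)octa-1,2,7-trien-4-yl 2-methylpropanoate
Conditions: (i-PrCO)2O, Et3N, DMAP (cat.), CH2Cl2, rt
Reagents that add atoms: 2-methylpropanoic anhydride, CC(C)C(=O)OC(=O)C(C)C
Why: DMAP-catalysed acylation installs the isobutyrate of the target with retention at the hindered allenyl carbinol.

Step 11
Reactants: 16 (4S,5S,6S)-6-[(4R)-2,2-dimethyl-1,3-dioxolan-4-yl]-6-methyl-5-(prop-1-en-2-yl)octa-1,2,7-trien-4-yl 2-methylpropanoate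
Product: 17 (2R,3S,4S,5S)-3-ethenyl-1,2-dihydroxy-3-methyl-4-(prop-1-en-2-yl)octa-6,7-dien-5-yl 2-methylpropanoate
Conditions: AcOH/H2O (4:1), 40 °C
Reagents that add atoms: none
Why: Mild acid hydrolysis of the terminal acetonide should free the 1,2-diol while the ester, the allene and the alkenes are stable to dilute acetic acid.

Step 12
Reactants: 17 (2R,3S,4S,5S)-3-ethenyl-1,2-dihydroxy-3-methyl-4-(prop-1-en-2-yl)octa-6,7-dien-5-yl 2-methylpropanoate
Product: 18 (2R,3S,4S,5S)-3-ethenyl-3-methyl-4-(prop-1-en-2-yl)-1,2-bis[(triethylsilyl)oxy]octa-6,7-dien-5-yl 2-methylpropanoate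
Conditions: Et3SiOTf, 2,6-lutidine, CH2Cl2, −78 → 0 °C
Reagents that add atoms: triethylsilyl trifluoromethanesulfonate, CC[Si](CC)(CC)OS(=O)(=O)C(F)(F)F
Why: Silylation with the silyl triflate is forceful enough to protect the hindered secondary hydroxyl next to the quaternary carbon as well as the primary one.

Step 13
Reactants: 18 (2R,3S,4S,5S)-3-ethenyl-3-methyl-4-(prop-1-en-2-yl)-1,2-bis[(triethylsilyl)oxy]octa-6,7-dien-5-yl 2-methylpropanoate
Product: 19 (2R,3S,4S,5S)-3-ethenyl-3-methyl-1-oxo-4-(prop-1-en-2-yl)-2-[(triethylsilyl)oxy]octa-6,7-dien-5-yl 2-methylpropanoate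
Conditions: (COCl)2, DMSO, CH2Cl2, −78 → −30 °C; Et3N, −78 °C → rt
Reagents that add atoms: none
Why: Under Swern conditions the chlorosulfonium salt cleaves and oxidises only the unhindered primary triethylsilyl ether, giving the α-silyloxy aldehyde directly while the secondary silyl ether, the ester and the allene remain.

Step 14
Reactants: 19 (2R,3S,4S,5S)-3-ethenyl-3-methyl-1-oxo-4-(prop-1-en-2-yl)-2-[(triethylsilyl)oxy]octa-6,7-dien-5-yl 2-methylpropanoate
Product: 21 (3aS,4R,5S,6S,7R,7aS)-6-ethenyl-7-hydroxy-6-methyl-3-methylidene-2-oxo-5-(prop-1-en-2-yl)octahydro-1-benzofuran-4-yl 2-methylpropanoate, via triethylsilyl ether 20 (not isolated)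
Conditions: Ru3(CO)12 (5 mol %), CO (20 atm), 1,4-dioxane, 120 °C; then HF·pyridine, THF, 0 °C
Reagents that add atoms: carbon monoxide, [C-]#[O+]
Why: Zerovalent ruthenium carbonyl, formed from Ru3(CO)12 under CO, binds the aldehyde C=O and the internal allene π-bond and couples them oxidatively to an oxaruthenacyclopentane (C3a–C7a bond), CO inserts into the Ru–C3 bond (C2–C3 bond) and C–O reductive elimination closes O1–C2 and returns the catalyst. This is the allenic hetero-Pauson–Khand reaction, a [2+2+1] carbonylative cycloaddition established for δ-allenyl aldehydes. The cyclohexane is closed in a 6-exo mode with respect to both the carbonyl and the allene, the lactone by the [2+2+1] assembly on the metal. C3a and C7a are cis because both new bonds of the metallacycle form on one face, and their sense relative to C4–C7 follows from a chair-like transition state with the 4-isobutyryloxy, 5-isopropenyl, 6-vinyl and 7-silyloxy groups equatorial and the C7–O bond anti to the forming bond (polar Felkin–Anh), which puts O1 axial and C3 equatorial. The step needs the internal and not the terminal allene π-bond to react and the vinyl and isopropenyl groups to stay out, which the six- over seven-membered closure and the weak binding of isolated alkenes to the ruthenium carbonyl under CO pressure should secure. HF·pyridine then cleaves the triethylsilyl ether of 20 in the same flask.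

Step 15
Reactants: 21 (3aS,4R,5S,6S,7R,7aS)-6-ethenyl-7-hydroxy-6-methyl-3-methylidene-2-oxo-5-(prop-1-en-2-yl)octahydro-1-benzofuran-4-yl 2-methylpropanoate
Product: 22 (3aS,4R,5S,6S,7R,7aS)-6-ethenyl-7-hydroxy-5-(3-hydroxyprop-1-en-2-yl)-6-methyl-3-methylidene-2-oxo-octahydro-1-benzofuran-4-yl 2-methylpropanoate
Conditions: SeO2 (cat.), t-BuOOH, CH2Cl2, rt
Reagents that add atoms: tert-butyl hydroperoxide, CC(C)(C)OO
Why: Selenium dioxide allylic hydroxylation (ene reaction then [2,3]-shift) should take the isopropenyl methyl, because the C5 methine is shielded by the quaternary centre, the vinyl group has no allylic hydrogen and the electron-poor methylidene lactone does not engage in the ene step.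

Step 16
Reactants: 22 (3aS,4R,5S,6S,7R,7aS)-6-ethenyl-7-hydroxy-5-(3-hydroxyprop-1-en-2-yl)-6-methyl-3-methylidene-2-oxo-octahydro-1-benzofuran-4-yl 2-methylpropanoate
Product: 23 (3aS,4S,5S,6S,7R,7aS)-6-ethenyl-7-hydroxy-5-[(2S)-2-(hydroxymethyl)oxiran-2-yl]-6-methyl-3-methylidene-2-oxo-octahydro-1-benzofuran-4-yl 2-methylpropanoate
Conditions: Ti(Oi-Pr)4 (20 mol %), L-(+)-diethyl tartrate (24 mol %), t-BuOOH, 4 Å molecular sieves, CH2Cl2, −20 °C
Reagents that add atoms: tert-butyl hydroperoxide, CC(C)(C)OO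
Why: Sharpless asymmetric epoxidation acts only on the allylic alcohol, and L-(+)-tartrate should deliver oxygen to the face that gives the (2S)-oxirane, as it does for other 2-substituted prop-2-en-1-ols, so the oxirane stereocentre is set by the reagent.

Step 17
Reactants: 23 (3aS,4S,5S,6S,7R,7aS)-6-ethenyl-7-hydroxy-5-[(2S)-2-(hydroxymethyl)oxiran-2-yl]-6-methyl-3-methylidene-2-oxo-octahydro-1-benzofuran-4-yl 2-methylpropanoate
Product: 24 (3aS,4S,5S,6S,7R,7aS)-6-ethenyl-5-[(2R)-2-formyloxiran-2-yl]-7-hydroxy-6-methyl-3-methylidene-2-oxo-octahydro-1-benzofuran-4-yl 2-methylpropanoate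
Conditions: TEMPO (cat.), PhI(OAc)2, CH2Cl2, rt
Reagents that add atoms: none
Why: Oxoammonium-mediated oxidation with TEMPO and PhI(OAc)2 is selective for the primary alcohol over the hindered C7 secondary alcohol and is mild enough for the epoxy aldehyde, whose descriptor changes from S to R by priority only.

Compound list
1 | methyl (4S)-2,2-dimethyl-1,3-dioxolane-4-carboxylate | COC(=O)[C@@H]1COC(C)(C)O1 | starting material
2 | (4S)-2,2-dimethyl-1,3-dioxolane-4-carbaldehyde | O=C[C@@H]1COC(C)(C)O1 | intermediate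
3 | (4R)-4-ethynyl-2,2-dimethyl-1,3-dioxolane | C#C[C@@H]1COC(C)(C)O1 | intermediate
4 | methyl 3-[(4R)-2,2-dimethyl-1,3-dioxolan-4-yl]prop-2-ynoate | COC(=O)C#C[C@@H]1COC(C)(C)O1 | intermediate
5 | methyl (2Z)-3-[(4R)-2,2-dimethyl-1,3-dioxolan-4-yl]but-2-enoate | COC(=O)/C=C(/C)[C@@H]1COC(C)(C)O1 | intermediate
6 | (2Z)-3-[(4R)-2,2-dimethyl-1,3-dioxolan-4-yl]but-2-en-1-ol | OC/C=C(/C)[C@@H]1COC(C)(C)O1 | intermediate
7 | 3-methylbut-2-enoyl chloride | CC(C)=CC(=O)Cl | starting material
8 | (2Z)-3-[(4R)-2,2-dimethyl-1,3-dioxolan-4-yl]but-2-en-1-yl 3-methylbut-2-enoate | CC(C)=CC(=O)OC/C=C(/C)[C@@H]1COC(C)(C)O1 | intermediate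
9 | {[(1Z)-1-{[(2Z)-3-[(4R)-2,2-dimethyl-1,3-dioxolan-4-yl]but-2-en-1-yl]oxy}-3-methylbuta-1,3-dien-1-yl]oxy}(trimethyl)silane | C=C(C)/C=C(\O[Si](C)(C)C)OC/C=C(/C)[C@@H]1COC(C)(C)O1 | intermediate
10 | trimethylsilyl (2S,3S)-3-[(4R)-2,2-dimethyl-1,3-dioxolan-4-yl]-3-methyl-2-(prop-1-en-2-yl)pent-4-enoate | C=C[C@@]([C@@H]1COC(C)(C)O1)(C)[C@H](C(=C)C)C(=O)O[Si](C)(C)C | intermediate
11 | (2S,3S)-3-[(4R)-2,2-dimethyl-1,3-dioxolan-4-yl]-3-methyl-2-(prop-1-en-2-yl)pent-4-en-1-ol | C=C[C@@]([C@@H]1COC(C)(C)O1)(C)[C@H](C(=C)C)CO | intermediate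
12 | (2S,3S)-3-[(4R)-2,2-dimethyl-1,3-dioxolan-4-yl]-3-methyl-2-(prop-1-en-2-yl)pent-4-enal | C=C[C@@]([C@@H]1COC(C)(C)O1)(C)[C@H](C(=C)C)C=O | intermediate
13 | (3R,4S,5S)-5-[(4R)-2,2-dimethyl-1,3-dioxolan-4-yl]-5-methyl-4-(prop-1-en-2-yl)hept-6-en-1-yn-3-ol | C=C[C@@]([C@@H]1COC(C)(C)O1)(C)[C@H](C(=C)C)[C@@H](O)C#C | intermediate
14 | (4R,5S,6S)-1-(dicyclohexylamino)-6-[(4R)-2,2-dimethyl-1,3-dioxolan-4-yl]-6-methyl-5-(prop-1-en-2-yl)oct-7-en-2-yn-4-ol | C=C[C@@]([C@@H]1COC(C)(C)O1)(C)[C@H](C(=C)C)[C@@H](O)C#CCN(C2CCCCC2)C2CCCCC2 | intermediate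
15 | (4S,5S,6S)-6-[(4R)-2,2-dimethyl-1,3-dioxolan-4-yl]-6-methyl-5-(prop-1-en-2-yl)octa-1,2,7-trien-4-ol | C=C[C@@]([C@@H]1COC(C)(C)O1)(C)[C@H](C(=C)C)[C@@H](O)C=C=C | intermediate
16 | (4S,5S,6S)-6-[(4R)-2,2-dimethyl-1,3-dioxolan-4-yl]-6-methyl-5-(prop-1-en-2-yl)octa-1,2,7-trien-4-yl 2-methylpropanoate | C=C[C@@]([C@@H]1COC(C)(C)O1)(C)[C@H](C(=C)C)[C@@H](OC(=O)C(C)C)C=C=C | intermediate
17 | (2R,3S,4S,5S)-3-ethenyl-1,2-dihydroxy-3-methyl-4-(prop-1-en-2-yl)octa-6,7-dien-5-yl 2-methylpropanoate | C=C[C@@]([C@@H](O)CO)(C)[C@H](C(=C)C)[C@@H](OC(=O)C(C)C)C=C=C | intermediate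
18 | (2R,3S,4S,5S)-3-ethenyl-3-methyl-4-(prop-1-en-2-yl)-1,2-bis[(triethylsilyl)oxy]octa-6,7-dien-5-yl 2-methylpropanoate | C=C[C@@]([C@@H](O[Si](CC)(CC)CC)CO[Si](CC)(CC)CC)(C)[C@H](C(=C)C)[C@@H](OC(=O)C(C)C)C=C=C | intermediate
19 | (2R,3S,4S,5S)-3-ethenyl-3-methyl-1-oxo-4-(prop-1-en-2-yl)-2-[(triethylsilyl)oxy]octa-6,7-dien-5-yl 2-methylpropanoate | C=C[C@@]([C@@H](O[Si](CC)(CC)CC)C=O)(C)[C@H](C(=C)C)[C@@H](OC(=O)C(C)C)C=C=C | intermediate
20 | (3aS,4R,5S,6S,7R,7aS)-6-ethenyl-6-methyl-3-methylidene-2-oxo-5-(prop-1-en-2-yl)-7-[(triethylsilyl)oxy]octahydro-1-benzofuran-4-yl 2-methylpropanoate | C=C[C@@]1(C)[C@H](C(=C)C)[C@@H](OC(=O)C(C)C)[C@@H]2C(=C)C(=O)O[C@@H]2[C@@H]1O[Si](CC)(CC)CC | intermediate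
21 | (3aS,4R,5S,6S,7R,7aS)-6-ethenyl-7-hydroxy-6-methyl-3-methylidene-2-oxo-5-(prop-1-en-2-yl)octahydro-1-benzofuran-4-yl 2-methylpropanoate | C=C[C@@]1(C)[C@H](C(=C)C)[C@@H](OC(=O)C(C)C)[C@@H]2C(=C)C(=O)O[C@@H]2[C@@H]1O | intermediate
22 | (3aS,4R,5S,6S,7R,7aS)-6-ethenyl-7-hydroxy-5-(3-hydroxyprop-1-en-2-yl)-6-methyl-3-methylidene-2-oxo-octahydro-1-benzofuran-4-yl 2-methylpropanoate | C=C[C@@]1(C)[C@H](C(=C)CO)[C@@H](OC(=O)C(C)C)[C@@H]2C(=C)C(=O)O[C@@H]2[C@@H]1O | intermediate
23 | (3aS,4S,5S,6S,7R,7aS)-6-ethenyl-7-hydroxy-5-[(2S)-2-(hydroxymethyl)oxiran-2-yl]-6-methyl-3-methylidene-2-oxo-octahydro-1-benzofuran-4-yl 2-methylpropanoate | C=C[C@@]1(C)[C@H]([C@]2(CO)CO2)[C@@H](OC(=O)C(C)C)[C@@H]2C(=C)C(=O)O[C@@H]2[C@@H]1O | intermediate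
24 | (3aS,4S,5S,6S,7R,7aS)-6-ethenyl-5-[(2R)-2-formyloxiran-2-yl]-7-hydroxy-6-methyl-3-methylidene-2-oxo-octahydro-1-benzofuran-4-yl 2-methylpropanoate | C=C[C@@]1(C)[C@H]([C@]2(C=O)CO2)[C@@H](OC(=O)C(C)C)[C@@H]2C(=C)C(=O)O[C@@H]2[C@@H]1O | target

Total step count: 17. Longest linear sequence: 17 steps (1 → 24); compound 7 enters in step 5.

Steps most likely to fail

Step 14. The ring-closing oxidative cyclisation may lose facial selectivity, because the productive chair places the aldehyde oxygen axial and syn to the axial C6 methyl. The low-valent metal may also ionise the allenylic ester at 120 °C. The fallback replaces carbonylation by carboxylation at low temperature. It sets out from 19, which would be treated with Ni(cod)2 (1 equiv), DBU and CO2 (1 atm) in THF at 0 °C. Zerovalent nickel couples CO2 with the central allene carbon, and the resulting allylnickel carboxylate adds through its substituted terminus to the tethered aldehyde. Acidic work-up should give 2-[(1R,2S,3R,4S,5S,6R)-4-ethenyl-2-hydroxy-4-methyl-6-[(2-methylpropanoyl)oxy]-5-(prop-1-en-2-yl)-3-[(triethylsilyl)oxy]cyclohexyl]prop-2-enoic acid F1. Lactonisation of F1 (PPTS, toluene, 60 °C) comes back to the route at 20, which is desilylated as in the second stage of step 14.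

Step 6. The diastereoselectivity may erode through a boat transition state (the dioxolanyl group is pseudo-axial), through leakage to the E-dienolate, or through a weak facial bias of the dioxolane at the trisubstituted alkene. The fallback moves stereocontrol from the substrate to the reagent. It sets out from 8, which would undergo a boron-enolate Ireland–Claisen rearrangement with a C2-symmetric 2-bromo-1,3-bis(4-methylphenylsulfonyl)-4,5-diphenyl-1,3,2-diazaborolidine and i-Pr2NEt in CH2Cl2 (−78 → 4 °C). The enantiomer of the reagent is chosen so that its preferred chair coincides with the one required. This should give (2S,3S)-3-[(4R)-2,2-dimethyl-1,3-dioxolan-4-yl]-3-methyl-2-(prop-1-en-2-yl)pent-4-enoic acid F2, and LiAlH4 reduction of F2 comes back to the route at 11.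

Step 8. The 1,2-induction may be low if the isopropenyl group competes with the quaternary carbon for the anti position, and the hindered aldehyde may enolise. The fallback replaces kinetic substrate control by an oxidation–reduction sequence that funnels both C4 epimers into one. It sets out from 12. Addition of LiC≡CSiMe3 (THF, −78 °C) would give (4S,5S)-5-[(4R)-2,2-dimethyl-1,3-dioxolan-4-yl]-5-methyl-4-(prop-1-en-2-yl)-1-(trimethylsilyl)hept-6-en-1-yn-3-ol F3 as an epimer mixture at C3. Dess–Martin oxidation would give (4S,5S)-5-[(4R)-2,2-dimethyl-1,3-dioxolan-4-yl]-5-methyl-4-(prop-1-en-2-yl)-1-(trimethylsilyl)hept-6-en-1-yn-3-one F4. Noyori transfer hydrogenation with RuCl[(R,R)-TsDPEN](p-cymene) in i-PrOH should then give, under reagent control, (3R,4S,5S)-5-[(4R)-2,2-dimethyl-1,3-dioxolan-4-yl]-5-methyl-4-(prop-1-en-2-yl)-1-(trimethylsilyl)hept-6-en-1-yn-3-ol F5. Desilylation of F5 (K2CO3, MeOH) comes back to the route at 13.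

Further compounds
F1 | step 14 | 2-[(1R,2S,3R,4S,5S,6R)-4-ethenyl-2-hydroxy-4-methyl-6-[(2-methylpropanoyl)oxy]-5-(prop-1-en-2-yl)-3-[(triethylsilyl)oxy]cyclohexyl]prop-2-enoic acid | C=C[C@@]1(C)[C@H](C(=C)C)[C@@H](OC(=O)C(C)C)[C@H](C(=C)C(=O)O)[C@H](O)[C@@H]1O[Si](CC)(CC)CC
F2 | step 6 | (2S,3S)-3-[(4R)-2,2-dimethyl-1,3-dioxolan-4-yl]-3-methyl-2-(prop-1-en-2-yl)pent-4-enoic acid | C=C[C@@]([C@@H]1COC(C)(C)O1)(C)[C@H](C(=C)C)C(=O)O
F3 | step 8 | (4S,5S)-5-[(4R)-2,2-dimethyl-1,3-dioxolan-4-yl]-5-methyl-4-(prop-1-en-2-yl)-1-(trimethylsilyl)hept-6-en-1-yn-3-ol (C3 epimer mixture) | C=C[C@@]([C@@H]1COC(C)(C)O1)(C)[C@H](C(=C)C)C(O)C#C[Si](C)(C)C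
F4 | step 8 | (4S,5S)-5-[(4R)-2,2-dimethyl-1,3-dioxolan-4-yl]-5-methyl-4-(prop-1-en-2-yl)-1-(trimethylsilyl)hept-6-en-1-yn-3-one | C=C[C@@]([C@@H]1COC(C)(C)O1)(C)[C@H](C(=C)C)C(=O)C#C[Si](C)(C)C
F5 | step 8 | (3R,4S,5S)-5-[(4R)-2,2-dimethyl-1,3-dioxolan-4-yl]-5-methyl-4-(prop-1-en-2-yl)-1-(trimethylsilyl)hept-6-en-1-yn-3-ol | C=C[C@@]([C@@H]1COC(C)(C)O1)(C)[C@H](C(=C)C)[C@@H](O)C#C[Si](C)(C)C
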